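**Overview**

- **Cuts:** the ring-B C1–OH goes back to C1–CHO via the formate. Then O–CH3 and C5'–Br of ring A are cut, ring A is de-aromatised to a cyclohexanone, and last the ether O–C1' bond is cut as an O–C(sp3) bond α to that ketone.
- **Enabling feature:** in ring A (5-bromo-2-methoxyphenoxy) the ether carbon C1' and the methoxy carbon C2' are neighbours, i.e. the α-carbon and carbonyl carbon of a 2-aryloxycyclohexanone. Loss of four ring hydrogens therefore gives this ortho-O,O arene directly.
- **Ring B:** the ether oxygen (C2) sits between C3–Br and C1–OH, with the second Br para (C5). This is the pattern of 3,5-dibromosalicylaldehyde with CHO standing in for OH.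
- **Forward:** ring B is bought aromatic and its phenoxide is alkylated by 2-chlorocyclohexanone. The carbocycle is dehydrogenated to ring A, then Br, CH3 and the ring-B OH are installed in that order.
- **Stereochemistry:** the target has none. The only centre on the way (α-carbon of the aryloxy ketone, racemic) is erased on aromatisation.

Key step: step 2

Remark: the target is achiral (no stereocentre, free rotation about both ether C–O bonds), so the demand for a single enantiomer is met by the constitution alone. Primed locants refer to ring A.

Step 1
Reactants: 1 2-chlorocyclohexanone (racemic); 2 3,5-dibromosalicylaldehyde (3,5-dibromo-2-hydroxybenzaldehyde)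
Product: 4 rac-3,5-dibromo-2-[(2-oxocyclohexyl)oxy]benzaldehyde, via 2-iodocyclohexanone 3 (not isolated)
Conditions: K2CO3 (1.0 equiv), KI (20 mol %), DMF, rt → 40 °C
Reagents that add atoms: none
Why: Williamson-type SN2 O-alkylation of a phenoxide by an α-haloketone with Finkelstein activation, in which the carbonyl-accelerated displacement should accept even this hindered, weakly nucleophilic phenoxide, while the marked acidity of 2 means that its salt and a single equivalent of carbonate hold too little ketone enolate for Favorskii contraction or for the spiro-aldol closure onto CHO (which cannot dehydrate and stays reversible) to become more than minor.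

Step 2
Reactants: 4 rac-3,5-dibromo-2-[(2-oxocyclohexyl)oxy]benzaldehyde
Product: 7 3,5-dibromo-2-(2-hydroxyphenoxy)benzaldehyde, via 2-aryloxycyclohex-2-enone 5 (not isolated), via 2-aryloxycyclohexa-2,5-dienone 6 (not isolated)
Conditions: I2 (20 mol %), DMSO, 100 °C, N2
Reagents that add atoms: none
Why: Iodine and the HI it liberates promote enolisation of 4 towards the oxygen-bearing α-carbon, iodination there and loss of HI to the enone 5; iodination at C6 and a second loss of HI give the cross-conjugated dienone 6, the keto tautomer of 7, whose enolisation is irreversible, and DMSO returns each HI to I2 at the cost of Me2S and water. The reaction type is the known iodine-catalysed, DMSO-driven dehydrogenative aromatisation of cyclohexanones and cyclohexenones to phenols, which already covers 2-substituted ketones giving ortho-substituted phenols and runs through 2-oxygenated cyclohexenones when it makes catechols. No ring is closed and no bond between the two fragments is made, since the existing six-membered carbocycle only passes from sp3 to sp2 by losing four hydrogens; no stereocentre arises and the racemic α-centre of 4 disappears. The ortho O,O pattern cannot be scrambled, because the carbonyl carbon becomes C–OH and its neighbour already bears the ether oxygen. The selectivity needed is chemoselectivity: without Pd or Cu the two C–Br bonds are left alone, the formyl group has no α-hydrogen to iodinate, and both positions ortho to the ether oxygen on ring B are occupied, which shuts off acid-induced cyclodehydration to a tetrahydrodibenzofuran. The aryloxy group stays on an α or vinylic carbon and is never β to an enol, so β-elimination of the phenoxide is not open, and once 5 has formed its α-carbon is sp2 and can no longer add to the aldehyde.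

Step 3
Reactants: 7 3,5-dibromo-2-(2-hydroxyphenoxy)benzaldehyde
Product: 8 3,5-dibromo-2-(5-bromo-2-hydroxyphenoxy)benzaldehyde
Conditions: NBS (1.0 equiv), MeCN, −20 → 0 °C, dark
Reagents that add atoms: N-bromosuccinimide (NBS), O=C1CCC(=O)N1Br
Why: Electrophilic aromatic bromination under the para-selective NBS/MeCN protocol for phenols, in which the free OH is by far the strongest donor and directs to its open para carbon C5' rather than the more crowded ortho C3', while ring B is deactivated by CHO and two Br and offers only positions meta to its oxygen, and one equivalent at low temperature in the dark should prevent a second bromination and radical attack on the aldehyde C–H.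

Step 4
Reactants: 8 3,5-dibromo-2-(5-bromo-2-hydroxyphenoxy)benzaldehyde
Product: 9 3,5-dibromo-2-(5-bromo-2-methoxyphenoxy)benzaldehyde
Conditions: MeI (3 equiv), then K2CO3 (1.5 equiv), acetone, 0 °C → rt
Reagents that add atoms: methyl iodide (MeI), CI
Why: Williamson O-methylation of the phenol, run with excess MeI charged before the base and in poorly ionising acetone so that the phenoxide is capped faster than it can attack the formyl-activated ipso carbon of ring B (Smiles O-to-O aryl shift, which would leave the bromine meta instead of para to the methoxy group).

Step 5
Reactants: 9 3,5-dibromo-2-(5-bromo-2-methoxyphenoxy)benzaldehyde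
Product: 10 3,5-dibromo-2-(5-bromo-2-methoxyphenoxy)phenyl formate
Conditions: mCPBA (1.5 equiv), CH2Cl2, 0 → 40 °C; crude product taken on after a thiosulfate/bicarbonate wash
Reagents that add atoms: meta-chloroperbenzoic acid (mCPBA), OOC(=O)c1cccc(Cl)c1
Why: Baeyer–Villiger (Dakin-type) oxidation of an aryl aldehyde, in which the peracid adds to the formyl group and the aryl carbon of the Criegee adduct, supported by the ortho ether oxygen, migrates to oxygen as is well known for brominated 2-alkoxy- and 2-aryloxybenzaldehydes, while the aryl bromides and both ethers are inert to mCPBA.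

Step 6
Reactants: 10 3,5-dibromo-2-(5-bromo-2-methoxyphenoxy)phenyl formate
Product: 11 3,5-dibromo-2-(5-bromo-2-methoxyphenoxy)phenol (target)
Conditions: K2CO3 (20 mol %), MeOH, 0 °C → rt; dil. HCl work-up
Reagents that add atoms: none
Why: Base-catalysed transesterification of a very labile aryl formate with methanol, which touches neither the ethers nor the C–Br bonds, and the liberated ring-B phenoxide cannot start an aryl shift because the ring it would have to attack is the electron-rich anisole ring.

**Compound list**

1 | 2-chlorocyclohexanone (racemic) | O=C1CCCCC1Cl | starting material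
2 | 3,5-dibromosalicylaldehyde | O=Cc1cc(Br)cc(Br)c1O | starting material
3 | 2-iodocyclohexanone (racemic, not isolated) | O=C1CCCCC1I | intermediate
4 | rac-3,5-dibromo-2-[(2-oxocyclohexyl)oxy]benzaldehyde | O=Cc1cc(Br)cc(Br)c1OC1CCCCC1=O | intermediate
5 | 3,5-dibromo-2-[(6-oxocyclohex-1-en-1-yl)oxy]benzaldehyde (not isolated) | O=Cc1cc(Br)cc(Br)c1OC1=CCCCC1=O | intermediate
6 | 3,5-dibromo-2-[(6-oxocyclohexa-1,4-dien-1-yl)oxy]benzaldehyde (not isolated) | O=Cc1cc(Br)cc(Br)c1OC1=CCC=CC1=O | intermediate
7 | 3,5-dibromo-2-(2-hydroxyphenoxy)benzaldehyde | O=Cc1cc(Br)cc(Br)c1Oc1ccccc1O | intermediate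
8 | 3,5-dibromo-2-(5-bromo-2-hydroxyphenoxy)benzaldehyde | O=Cc1cc(Br)cc(Br)c1Oc1cc(Br)ccc1O | intermediate
9 | 3,5-dibromo-2-(5-bromo-2-methoxyphenoxy)benzaldehyde | COc1ccc(Br)cc1Oc1c(C=O)cc(Br)cc1Br | intermediate
10 | 3,5-dibromo-2-(5-bromo-2-methoxyphenoxy)phenyl formate | COc1ccc(Br)cc1Oc1c(OC=O)cc(Br)cc1Br | intermediate
11 | 3,5-dibromo-2-(5-bromo-2-methoxyphenoxy)phenol | COc1ccc(Br)cc1Oc1c(O)cc(Br)cc1Br | target

Total step count: 6. Longest linear sequence: 6 steps (from 1 or 2 to 11).

**Steps most likely to fail**

**Risk 1, step 2.**
- Four processes could go wrong:
  - The α-iodo-α-aryloxy stage may ionise and be captured by the water that the DMSO turnover produces, with loss of the aryloxy group.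
  - Kornblum-type oxygenation at C6 may compete with elimination.
  - The α-carbon enol may add to the formyl group under acid before the first double bond is in place.
  - Ring iodination of the phenol product may drain the catalyst.
- The fallback sets out from 2 and comes back to the route at 7.
- The potassium salt of 2 is heated with commercial 2,3-epoxycyclohexanone (O=C1CCCC2OC12) in THF/DMPU.
- Opening of the epoxide at the α-carbon should give rac-trans-3,5-dibromo-2-[(2-hydroxy-6-oxocyclohexyl)oxy]benzaldehyde F1. This loses water in the same flask by E1cB to the enone 5, which is now isolated.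
- With the ether carbon already sp2, only two hydrogens remain to be removed. This is done by hydride abstraction with DDQ (1.1 equiv, cat. TsOH, dioxane, reflux) to give 7, without iodine and without an oxidant that generates water.
- Ring A still arises by dehydrogenation of the carbocycle.

**Risk 2, step 1.**
- Displacement by the doubly ortho-substituted, weakly nucleophilic phenoxide may be slow. That would leave time for base-induced consumption of the haloketone (Favorskii contraction, dehydrohalogenation) and for aldol closure of the product enolate onto the formyl group.
- The fallback sets out from 2 and comes back at 4.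
- Base-catalysed opening of cyclohexene oxide (C1CCC2OC2C1; cat. Cs2CO3, DMF, 90 °C) forms the C–O bond while no ketone is present. It should give rac-trans-3,5-dibromo-2-[(2-hydroxycyclohexyl)oxy]benzaldehyde F2.
- Dess–Martin periodinane in CH2Cl2 at rt then oxidises the secondary alcohol to 4 under neutral conditions that neither enolise the ketone nor touch the aryl aldehyde.

**Risk 3, step 5.**
- Hydrogen migration in the Criegee adduct may compete with aryl migration. The two bromines meta to the migrating carbon lower its migratory aptitude, and the twisted ether oxygen donates only weakly.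
- The fallback sets out from 9 and comes back at 11. It removes the migrating hydrogen from the problem.
- MeMgBr (THF, −78 °C, too cold for halogen–metal exchange) should give rac-1-[3,5-dibromo-2-(5-bromo-2-methoxyphenoxy)phenyl]ethanol F3.
- Dess–Martin oxidation gives 1-[3,5-dibromo-2-(5-bromo-2-methoxyphenoxy)phenyl]ethanone F4.
- Baeyer–Villiger oxidation (mCPBA, cat. TFA, CH2Cl2), where aryl competes only with methyl, gives 3,5-dibromo-2-(5-bromo-2-methoxyphenoxy)phenyl acetate F5.
- Methanolysis (K2CO3, MeOH) then delivers 11.

**Further compounds**

F1 | step 2 | rac-trans-3,5-dibromo-2-[(2-hydroxy-6-oxocyclohexyl)oxy]benzaldehyde (one enantiomer drawn) | O=Cc1cc(Br)cc(Br)c1O[C@@H]1C(=O)CCC[C@H]1O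
F2 | step 1 | rac-trans-3,5-dibromo-2-[(2-hydroxycyclohexyl)oxy]benzaldehyde (one enantiomer drawn) | O=Cc1cc(Br)cc(Br)c1O[C@@H]1CCCC[C@H]1O
F3 | step 5 | rac-1-[3,5-dibromo-2-(5-bromo-2-methoxyphenoxy)phenyl]ethanol | COc1ccc(Br)cc1Oc1c(C(C)O)cc(Br)cc1Br
F4 | step 5 | 1-[3,5-dibromo-2-(5-bromo-2-methoxyphenoxy)phenyl]ethanone | COc1ccc(Br)cc1Oc1c(C(C)=O)cc(Br)cc1Br
F5 | step 5 | 3,5-dibromo-2-(5-bromo-2-methoxyphenoxy)phenyl acetate | COc1ccc(Br)cc1Oc1c(OC(C)=O)cc(Br)cc1Br
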